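**Plan**
1. The target is triacontan-30-olide. Its single 31-membered ring consists of the ring O, C1(=O) and the 29 methylenes C2–C30 (seco-acid numbering). It is achiral, so no stereochemistry has to be set.
2. Enabling feature: the arc C2–C30 is an unbroken, unsubstituted polymethylene chain, so any four neighbouring ring CH2 groups can be carried as a buta-1,3-diyne. C23–C26 is chosen because the alcohol arm O–C30…C25 then becomes commercial hex-5-yn-1-ol.
3. Retrosynthetic cuts, in order: (a) reintroduce unsaturation at C17≡C18 and C23≡C24–C25≡C26; (b) cut the diyne sigma bond C24–C25 in the ring, an oxidative union of two acetylide carbons of like polarity; (c) cut the ester bond O–C1; (d) cut C16–C17 into an acetylide and a primary bromide.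
4. Forward order: join the chain at C16–C17 (C8 + C16), esterify (C24 + C6), close the only ring at C24–C25 by Eglinton coupling, then remove all three helper alkynes in one exhaustive hydrogenation.
5. No stereogenic unit exists at any stage of the route.

Key step: step 3

Remark on the chemistry: the SMILES is read as one carbonyl carbon, 29 ring CH2 groups and one ring oxygen (C30H58O2). All locants below follow the seco acid, with C1 the carbonyl carbon and C30 the O-bearing CH2.

**Step 1**
Reactants: 1 octa-1,7-diyne; 2 16-bromohexadecanoic acid
Product: 6 tetracosa-17,23-diynoic acid, via lithium octa-1,7-diyn-1-ide 3 (not isolated), via lithium 16-bromohexadecanoate 4 (not isolated), via lithium tetracosa-17,23-diynoate 5 (not isolated)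
Conditions: 1 (6 equiv), n-BuLi (2.5 equiv), THF, −78 to 0 °C; DMPU, then 2 (1 equiv) in THF, 0 °C to rt; 1 M HCl work-up; excess 1 removed by evaporation
Reagents that add atoms: none
Why: This is a classical SN2 alkylation of a lithium acetylide with a primary alkyl bromide in a dipolar aprotic cosolvent, run on the carboxylate salt 4 (formed when the first equivalent of 3 removes the acid proton, and inert to acetylide addition), with the large excess of cheap, volatile 1 holding the reaction to one of its two termini.

**Step 2**
Reactants: 6 tetracosa-17,23-diynoic acid; 7 hex-5-yn-1-ol
Product: 9 hex-5-yn-1-yl tetracosa-17,23-diynoate, via O-acylisourea 8 (not isolated)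
Conditions: DCC (1.2 equiv), DMAP (0.1 equiv), CH2Cl2, 0 °C to rt
Reagents that add atoms: none
Why: In this Steglich esterification, DMAP-catalysed acyl transfer from the O-acylisourea 8 to the unhindered primary alcohol runs under essentially neutral conditions that leave the three alkynes and both C(sp)–H bonds untouched.

**Step 3**
Reactants: 9 hex-5-yn-1-yl tetracosa-17,23-diynoate
Product: 11 triaconta-17,23,25-triyn-30-olide (1-oxacyclohentriaconta-18,24,26-triyn-2-one), via dicopper bis-acetylide 10 (not isolated)
Conditions: Cu(OAc)2 (10 equiv), pyridine/Et2O (3:1), 45 °C, Ar; 9 added by syringe pump over 36 h (final ca. 1 mM); aq. NH4Cl/EDTA wash, silica plug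
Reagents that add atoms: none
Why: Pyridine-assisted cupration of the two terminal C(sp)–H bonds (C24–H of the acyl chain and C25–H of the hexynyl arm) gives the bis-acetylide 10, which divalent copper oxidises within a dinuclear acetylide cluster, and collapse of that cluster joins the two equally nucleophilic acetylide carbons as the C24–C25 bond while two Cu(OAc)2 end as monovalent CuOAc. The closest known reaction type is the Glaser–Eglinton macrocyclisation of ester-tethered alpha,omega-diynes to macrolactones. The one ring formed is the 31-membered lactone, closed end to end with both reacting alkynes becoming endocyclic as a linear C23–C26 buta-1,3-diyne rod that a ring of this size holds without strain. No stereocenter is created. The step needs ring closure to outrun chain growth, which is secured by slow addition into a large excess of oxidant so that the stationary concentration of uncoupled termini stays far below the effective molarity of a strain-free large ring, helped by the rigid alkyne units that take rotors out of the tether. It also needs site selectivity among three alkynes, which is intrinsic because only the two C–H-bearing termini can be metalated, whereas the internal C17≡C18 alkyne and the ester are inert to Cu(OAc)2/pyridine.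

**Step 4**
Reactants: 11 triaconta-17,23,25-triyn-30-olide
Product: 12 triacontan-30-olide (1-oxacyclohentriacontan-2-one; target)
Conditions: H2 (1–3 bar), Pd/C (10 wt % Pd), EtOAc/THF, rt to 40 °C
Reagents that add atoms: none
Why: Exhaustive heterogeneous catalytic hydrogenation should take up six equivalents of H2 and turn the conjugated diyne and the isolated alkyne into six methylene pairs, while the lactone, which has no allylic, propargylic or benzylic C–O bond, is inert and no stereocenter arises.

**Compound list**
1 | octa-1,7-diyne | C#CCCCCC#C | starting material
2 | 16-bromohexadecanoic acid | OC(=O)CCCCCCCCCCCCCCCBr | starting material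
3 | lithium octa-1,7-diyn-1-ide | [Li]C#CCCCCC#C | intermediate
4 | lithium 16-bromohexadecanoate | [Li+].[O-]C(=O)CCCCCCCCCCCCCCCBr | intermediate
5 | lithium tetracosa-17,23-diynoate | [Li+].[O-]C(=O)CCCCCCCCCCCCCCCC#CCCCCC#C | intermediate
6 | tetracosa-17,23-diynoic acid | OC(=O)CCCCCCCCCCCCCCCC#CCCCCC#C | intermediate
7 | hex-5-yn-1-ol | OCCCCC#C | starting material
8 | O-(tetracosa-17,23-diynoyl)-N,N'-dicyclohexylisourea | O=C(OC(=NC1CCCCC1)NC1CCCCC1)CCCCCCCCCCCCCCCC#CCCCCC#C | intermediate
9 | hex-5-yn-1-yl tetracosa-17,23-diynoate | C#CCCCCOC(=O)CCCCCCCCCCCCCCCC#CCCCCC#C | intermediate
10 | dicopper bis-acetylide of 9 (both termini C–Cu) | [Cu]C#CCCCCOC(=O)CCCCCCCCCCCCCCCC#CCCCCC#C[Cu] | intermediate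
11 | triaconta-17,23,25-triyn-30-olide | O=C1CCCCCCCCCCCCCCCC#CCCCCC#CC#CCCCCO1 | intermediate
12 | triacontan-30-olide (1-oxacyclohentriacontan-2-one) | O=C1CCCCCCCCCCCCCCCCCCCCCCCCCCCCCO1 | target

**Step count**
Total step count: 4.
Longest linear sequence: 4 steps (1 or 2 → 6 → 9 → 11 → 12).

**Steps most likely to fail**

1. **Step 3.** Intermolecular coupling may outrun ring closure, so that chain growth to linear and cyclic oligomers consumes the substrate.
   - The fallback sets out from 6 and 7 and comes back at 11.
   - It makes the alkyne–alkyne bond between two molecules at ordinary concentration and closes the ring afterwards at the acyl–oxygen bond.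
   - Bromination of 7 at the alkyne terminus (NBS, cat. AgNO3, acetone) should give 6-bromohex-5-yn-1-ol F1.
   - Cadiot–Chodkiewicz coupling of F1 with 6 (cat. CuCl, NH2OH·HCl, n-BuNH2, THF/MeOH/H2O, 0 °C to rt, acidic work-up) should give 30-hydroxytriaconta-17,23,25-triynoic acid F2.
   - Shiina macrolactonisation of F2 (2-methyl-6-nitrobenzoic anhydride, DMAP, CH2Cl2, slow addition) should then deliver 11.

2. **Step 1.** Alkylation may occur at both alkyne termini. Substitution on the sparingly soluble lithium carboxylate may also be slow enough for loss of HBr by elimination to compete.
   - The fallback sets out from 2 (with 1) and comes back at 6.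
   - It replaces the stoichiometric acetylide substitution by a catalytic cross-coupling on a masked acid.
   - Fischer esterification of 2 (MeOH, cat. H2SO4, reflux) should give methyl 16-bromohexadecanoate F3.
   - A Sonogashira-type coupling of this unactivated primary bromide with excess 1 ([Pd(allyl)Cl]2, 1,3-bis(1-adamantyl)imidazolium chloride, CuI, Cs2CO3, DMF/Et2O, 45–60 °C, Ar) should give methyl tetracosa-17,23-diynoate F4.
   - Saponification of F4 (LiOH, THF/H2O, then dilute HCl) returns 6.

3. **Step 4.** Hydrogen uptake may stall at a partly reduced olefinic stage. The likely causes are poisoning of the metal surface by traces of copper or pyridine and coating of the catalyst by the waxy product.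
   - The fallback sets out from 11 and comes back at 12.
   - It replaces surface catalysis by concerted, metal-free hydrogen transfer from diimide.
   - Diimide is generated in situ from a large excess of 2-nitrobenzenesulfonyl hydrazide and Et3N in CH2Cl2/THF at rt.
   - Diimide is indifferent to such poisons and to the lactone.
   - The fallback passes through no new isolable compound (entry F0).

**Further compounds**
F1 | step 3 | 6-bromohex-5-yn-1-ol | OCCCCC#CBr
F2 | step 3 | 30-hydroxytriaconta-17,23,25-triynoic acid | OC(=O)CCCCCCCCCCCCCCCC#CCCCCC#CC#CCCCCO
F3 | step 1 | methyl 16-bromohexadecanoate | COC(=O)CCCCCCCCCCCCCCCBr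
F4 | step 1 | methyl tetracosa-17,23-diynoate | COC(=O)CCCCCCCCCCCCCCCC#CCCCCC#C
F0 | step 4 | none | none
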